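The data come from a simulation for an exercise; noise was put on by code.

The green run was my one witness for the flasks autumn and dawn.

| flask | substrate | partner | temperature | remark | time |
|---|---|---|---|---|---|
| green | 10 mM | 12 mM | 70 °C | run made earlier |  |
| autumn | 10 mM | 8.00 mM | 70 °C |  | 40 min |
| dawn | 10 mM | 8.00 mM | 90 °C |  | 40 min |

green run (percent of the substrate charged)

| time / min | target / % | substrate / % |
|---|---|---|
| 0.333 | 7.3 | 67.9 |
| 1.00 | 28.9 | 31.6 |
| 2.00 | 49.4 | 10.9 |
| 3.00 | 56.1 | 4.0 |
| 4.00 | 59.3 | 0.7 |

(standard deviation of a reading: 1 percentage point)

- the analysis behind the earlier runs scatters by 1 percentage point, standard deviation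
- the earlier runs do not show what temperature does; that part of a forecast is a guess

- the flask that comes out highest in amount of target, in percent of the substrate charged, or "all alike" when all lie within 1.5 percentage points (autumn / dawn / all alike)
- target at the end, in percent of the substrate charged, autumn
- target at the end, in percent of the substrate charged, dawn

I ordered what the green run showed by time scale. Substrate moved first, falling with a first-order rate constant k of about 1.10 min⁻¹, which is a lifetime of 0.911 min. Target followed and was still rising at the last readings: 56.1% at 3.00 min, 59.3% at 4.00 min. On the last rung stood the material that was neither substrate nor target: it read 39.5% at 1.00 min and 40.0% at 4.00 min, a change within the scatter of 1 percentage point.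

So the 40 min of autumn, far longer than that lifetime, lay well past the last green reading, and I reckoned on the end state. That material did not shrink while target rose, so I read partner as the limiting reagent. I therefore carried one quantity, the partner yield Y, the target made per partner charged, in moles: 0.494 in the green run. Applied to autumn, my reckoning gave 39.5%. For dawn I had no grounds, since temperature was unseen.

The forecast gave 40% for autumn (range 37.5% to 42%) and 40% for dawn (range 32% to 42%), and called the flasks all alike, “unless heat opens a loss of partner or product, which is a guess”.

The flasks gave 43.3% in autumn and 33.6% in dawn, so the highest was autumn.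

    substrate → intermediate (k = 1.13 min⁻¹, Ea = 81.0 kJ mol⁻¹)
    partner + intermediate → target (k = 150 M⁻¹ min⁻¹, Ea = 55.0 kJ mol⁻¹)
    2 intermediate → homo product (k = 2.71 M⁻¹ min⁻¹, Ea = 71.0 kJ mol⁻¹)
    substrate → decomposition product (k = 4.69 × 10⁻⁵ min⁻¹, Ea = 114 kJ mol⁻¹)
    partner → decomposed reagent (k = 0.436 min⁻¹, Ea = 89.0 kJ mol⁻¹)
    (constants at 70 °C)

Y came out at 0.541 in autumn and 0.420 in dawn, lower in the hotter flask, and what heat does to the loss of partner pulls it down: decomposed reagent took 3.67 mM in autumn and 4.64 mM in dawn. The run without that temperature effect turns the gap, dawn minus autumn, from −9.7 points to 20 points. A further flask like autumn, charged with 4.8 mM of partner, was promised 23.7% by the green Y and gave 27.4%, a Y of 0.570.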